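1. Numbering: the C15 chain runs from C1 (alkyne CH) to C15 (ethyl CH3). The oxocane ring is O–C6–C7–C8–C9–C10–C11–C12.
2. Retrosynthetic cuts, in order: the O10 protecting group and the three acetates, then C3=C4 (enyne olefination), then the ring bond O–C12 (epoxide opening by O6), then C12–C13 (chloroallylboration). Last, C6–C7 and C9–C10 are cut together, which leaves propane-1,3-diol (C7–C8–C9) and two molecules of one allenyl ether (C4–C6 and C10–C12).
3. Enabling feature: ring atoms C6, C7, C9 and C10 are all R and carry a syn/anti/syn tetraol pattern. The C6–C10 arc of the oxocane therefore has a local C2 axis through the methylene C8, and one catalyst-controlled event acting twice on a C3 diol can build both halves.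
4. Forward order: a three-component two-directional coupling gives a C2-symmetric C9 diene. Both vinyl groups are hydroborated, and one oxidative acetalisation then differentiates the two ends and distinguishes O6 from O10. The right end is extended to C15, the only ring is closed by 8-exo epoxide opening, and the enyne, the acetates and the PMB removal follow.
5. Stereochemistry: C6, C7, C9 and C10 come from the chiral ruthenium catalyst of the key step. C12 and C13 come from a pinene-derived chloroallylborane followed by two SN2 inversions: at C13 on epoxide closure, and at C12 on ring closure, which fixes the trans C6/C12 relation. The Z-alkene comes from a Peterson olefination.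
6. Helpers: the PMB group carried by the allene chelates and directs the allyl-metal. Later one copy becomes the O4/O6 acetal and leaves to expose the ring oxygen, while the other masks the C10 hydroxyl until the last step.

Key step: step 3

Abbreviations: PMB = 4-methoxybenzyl, TBS = tert-butyldimethylsilyl, TIPS = triisopropylsilyl, Ipc = isopinocampheyl. Locants C4–C15 and O4–O13 refer to the numbering above.
Assumption: (S)-BINAP is taken to give the R-configured carbinols in step 3. If the sense of induction is the opposite, (R)-BINAP is used and nothing else changes.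

Step 1
Reactants: 1 4-methoxybenzyl alcohol; 2 propargyl bromide (3-bromoprop-1-yne)
Product: 3 4-methoxybenzyl propargyl ether
Conditions: NaH, THF, 0 °C to rt
Reagents that add atoms: none
Why: Williamson ether synthesis between a primary alkoxide and an unhindered propargylic bromide, in which no stereocentre is formed.

Step 2
Reactants: 3 4-methoxybenzyl propargyl ether
Product: 4 4-methoxybenzyl allenyl ether
Conditions: KOt-Bu (0.3 equiv), THF, rt
Reagents that add atoms: none
Why: Base-catalysed propargyl-to-allenyl ether isomerisation, which under catalytic KOt-Bu at room temperature should stop at the allenyl ether and creates no stereocentre.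

Step 3
Reactants: 5 propane-1,3-diol; 4 4-methoxybenzyl allenyl ether (2.5 equiv)
Product: 9 (3R,4R,6R,7R)-3,7-bis[(4-methoxybenzyl)oxy]nona-1,8-diene-4,6-diol, via 3-hydroxypropanal 6 (not isolated), via mono-adduct diol 7 (not isolated), via hydroxy aldehyde 8 (not isolated)
Conditions: H2Ru(CO)(PPh3)3 (5 mol %), (S)-BINAP (5 mol %), Bu4NI (10 mol %), THF, 80 °C, sealed tube
Reagents that add atoms: none
Why: Proposed new method: the ruthenium hydride adds to the central carbon of allene 4 and chelation by the ether oxygen holds the resulting σ-allyl as its (Z)-isomer, while dehydrogenation of one primary carbinol of 5 supplies aldehyde 6, so that addition through a closed chair transition state makes C9–C10 and gives 7, whose remaining primary carbinol is dehydrogenated to 8 and allylated in the same way to make C6–C7. The closest known reaction types are the ruthenium–BINAP hydrogen auto-transfer coupling of primary alcohols with 1,1-disubstituted alkoxyallenes, which gives syn diol monoethers, and the iridium-catalysed two-directional allylation of propane-1,3-diol; the new element is their union with a monosubstituted alkoxyallene. No ring is closed. The carbinol centres C7 and C9 are set by the BINAP-controlled aldehyde face and the ether centres C6 and C10 by the (Z)-allyl geometry relayed through the chair, which gives the syn relation in each half and, as the same catalyst acts twice, the anti C7/C9 relation of the C2-symmetric all-R array. The step needs oxidation of primary in preference to secondary carbinols and must never pass through malondialdehyde, which the redox relay at one terminus at a time and the slower dehydrogenation of the hindered secondary alcohols should secure. A wrong first addition is carried into a separable pseudo-meso diastereomer, so the C2 product should be enriched beyond the selectivity of a single addition.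

Step 4
Reactants: 9 (3R,4R,6R,7R)-3,7-bis[(4-methoxybenzyl)oxy]nona-1,8-diene-4,6-diol
Product: 10 (3R,4R,6R,7R)-4,6-bis[(tert-butyldimethylsilyl)oxy]-3,7-bis[(4-methoxybenzyl)oxy]nona-1,8-diene
Conditions: TBSOTf, 2,6-lutidine, CH2Cl2, −78 to 0 °C
Reagents that add atoms: tert-butyldimethylsilyl triflate CC(C)(C)[Si](C)(C)OS(=O)(=O)C(F)(F)F
Why: Silyl triflate silylation of the two homotopic hindered secondary carbinols, chosen because silyl ether oxygens are poor nucleophiles and survive every step up to the fluoride treatment; no stereocentre is touched.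

Step 5
Reactants: 10 bis-TBS bis-PMB diene
Product: 12 (3R,4R,6R,7R)-4,6-bis[(tert-butyldimethylsilyl)oxy]-3,7-bis[(4-methoxybenzyl)oxy]nonane-1,9-diol, via bis-borane 11 (not isolated)
Conditions: 9-BBN, THF, 0 °C to rt; then NaOH, H2O2, 0 °C
Reagents that add atoms: hydrogen peroxide OO; 9-borabicyclo[3.3.1]nonane B1C2CCCC1CCC2 (its atoms stay only in 11)
Why: Two-directional anti-Markovnikov hydroboration–oxidation, in which the bulky 9-BBN should place boron on both terminal carbons (C4 and C12) and the oxidation leaves the four existing centres untouched.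

Step 6
Reactants: 12 C2-symmetric C4,C12-diol
Product: 13 (3R,4R,6R)-4,6-bis[(tert-butyldimethylsilyl)oxy]-3-[(4-methoxybenzyl)oxy]-6-[(2R,4R)-2-(4-methoxyphenyl)-1,3-dioxan-4-yl]hexan-1-ol
Conditions: DDQ (1 equiv), 4 Å MS, CH2Cl2, −10 °C
Reagents that add atoms: none
Why: Oxidative acetalisation of a PMB ether with DDQ under anhydrous conditions, in which the benzylic oxocarbenium ion is trapped by the 1,3-related primary hydroxyl; as the two halves of 12 are homotopic one equivalent of oxidant can give only one mono-acetal (unreacted and doubly oxidised material is separated and recycled), and the new acetal centre should take the diequatorial 2,4-cis arrangement.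

Step 7
Reactants: 13 C12 alcohol with O4/O6 acetal
Product: 14 the corresponding C12 aldehyde (hexanal analogue of 13)
Conditions: Dess–Martin periodinane, NaHCO3, CH2Cl2, 0 °C to rt
Reagents that add atoms: none
Why: Dess–Martin oxidation under bicarbonate buffer, mild enough to keep the acetal and to avoid β-elimination of the C10 PMB ether; no stereocentre is affected.

Step 8
Reactants: 14 C12 aldehyde
Product: 16 (12R,13R)-13-chloro-12-hydroxy C14=C15 vinyl chlorohydrin (O4/O6 acetal, O7/O9 TBS, O10 PMB), via borinate 15 (not isolated)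
Conditions: allyl chloride, LiN(c-C6H11)2, (−)-Ipc2BOMe, Et2O, −95 °C; BF3·OEt2; then 14, −95 °C; then H2O2, pH 7 buffer
Reagents that add atoms: allyl chloride C=CCCl; (−)-B-methoxydiisopinocampheylborane COB([C@@H]1C[C@@H]2C[C@H]([C@H]1C)C2(C)C)[C@@H]1C[C@@H]2C[C@H]([C@H]1C)C2(C)C (its atoms stay only in 15)
Why: (Z)-γ-Chloroallylboration with a diisopinocampheylborane, in which the closed chair transition state turns the Z geometry into the syn chlorohydrin and the (+)-α-pinene-derived ligands choose the aldehyde face (the sense that gives (R)-pent-4-en-2-ol from acetaldehyde), so that 12R and 13R are set under reagent control.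

Step 9
Reactants: 16 vinyl chlorohydrin
Product: 17 (12R,13R)-13-chloro-12-hydroxy compound with saturated C14–C15 ethyl end
Conditions: 2-nitrobenzenesulfonyl hydrazide, Et3N, CH2Cl2, rt
Reagents that add atoms: none
Why: Diimide reduction, which saturates the monosubstituted C14=C15 alkene without hydrogenolysis of the allylic chloride, the PMB ether or the acetal.

Step 10
Reactants: 17 ethyl chlorohydrin
Product: 19 (6R,7R,9R,10R,12R,13S)-cis-12,13-epoxy-4,6-diol (O7/O9 TBS, O10 PMB), via chlorohydrin triol 18 (not isolated)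
Conditions: PPTS, MeOH, rt; concentrate; then DBU, CH2Cl2, rt
Reagents that add atoms: none
Why: Acid-catalysed transacetalisation to methanol frees O4 and O6, and DBU then closes the chlorohydrin by 3-exo-tet SN2 displacement with inversion at C13 to the cis (12R,13S)-epoxide, an aprotic amine base being used to avoid silyl migration from O7 to O6.

Step 11
Reactants: 19 epoxy diol
Product: 22 (6R,7R,9R,10R,12S,13S)-oxocane 4,13-diol (O7/O9 TBS, O10 PMB), via bis-stannyl ether 20 (not isolated), via cyclised stannyl ether 21 (not isolated)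
Conditions: (Bu3Sn)2O, toluene, reflux, −H2O; then Zn(OTf)2, toluene (high dilution), 90 °C; aq KF
Reagents that add atoms: bis(tributyltin) oxide CCCC[Sn](CCCC)(CCCC)O[Sn](CCCC)(CCCC)CCCC (its atoms stay only in 20 and 21)
Why: Intramolecular exo opening of an epoxide by a tin alkoxide under Zn(OTf)2 activation (8-exo-tet), a reaction type that has served for eight-membered Laurencia-type ethers; backside attack of O6 inverts C12 to 12S, which fixes both the trans C6/C12 and the syn C12/C13 relations, while O7, O9 and O10 are blocked and the primary tin alkoxide could only form a ten-membered ring.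

Step 12
Reactants: 22 oxocane diol
Product: 23 oxocane C4 aldehyde with free C13 hydroxyl
Conditions: TEMPO (cat.), PhI(OAc)2, CH2Cl2, rt
Reagents that add atoms: none
Why: Oxoammonium (TEMPO) oxidation with PhI(OAc)2, selective for the primary C4 alcohol over the secondary C13 alcohol and harmless to the PMB ether.

Step 13
Reactants: 23 oxocane aldehyde
Product: 24 (3Z)-1-TIPS-enyne oxocane (O7/O9 TBS, O10 PMB, free C13 hydroxyl)
Conditions: 1,3-bis(triisopropylsilyl)propyne, n-BuLi, THF, −78 °C; then 23, −78 to 0 °C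
Reagents that add atoms: 1,3-bis(triisopropylsilyl)propyne CC(C)[Si](C(C)C)(C(C)C)CC#C[Si](C(C)C)(C(C)C)C(C)C
Why: Peterson olefination with lithiated 1,3-bis(triisopropylsilyl)propyne, whose bulky silyl groups should steer the addition–elimination to the Z-enyne, a second equivalent of the reagent covering the free C13 hydroxyl.

Step 14
Reactants: 24 TIPS-enyne
Product: 25 (3Z)-enyne oxocane 7,9,13-triol with O10 PMB
Conditions: Bu4NF, THF, 0 °C to rt
Reagents that add atoms: none
Why: Fluoride-induced desilylation removes the two TBS ethers and the alkynyl TIPS group in one operation while no ester is yet present that could migrate.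

Step 15
Reactants: 25 triol
Product: 26 7,9,13-triacetate with O10 PMB
Conditions: Ac2O, pyridine, DMAP (cat.), CH2Cl2, rt
Reagents that add atoms: acetic anhydride CC(=O)OC(C)=O
Why: DMAP-catalysed acetylation of the three free secondary hydroxyls (O7, O9, O13), O10 being still masked as its PMB ether.

Step 16
Reactants: 26 triacetate PMB ether
Product: 27 target CNP0171306.2
Conditions: DDQ, CH2Cl2–pH 7 buffer, 0 °C
Reagents that add atoms: none
Why: Oxidative PMB cleavage with DDQ in a buffered two-phase medium, a non-basic method that should leave the acetates in place (no O9-to-O10 acetyl shift) and tolerate the Z-enyne.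

Compound list
1 | 4-methoxybenzyl alcohol | COc1ccc(CO)cc1 | starting material
2 | propargyl bromide | C#CCBr | starting material
3 | 4-methoxybenzyl propargyl ether | C#CCOCc1ccc(OC)cc1 | intermediate
4 | 4-methoxybenzyl allenyl ether | C=C=COCc1ccc(OC)cc1 | intermediate
5 | propane-1,3-diol | OCCCO | starting material
6 | 3-hydroxypropanal | O=CCCO | intermediate
7 | (3R,4R)-4-[(4-methoxybenzyl)oxy]hex-5-ene-1,3-diol | OCC[C@@H](O)[C@H](OCc1ccc(OC)cc1)C=C | intermediate
8 | (3R,4R)-3-hydroxy-4-[(4-methoxybenzyl)oxy]hex-5-enal | O=CC[C@@H](O)[C@H](OCc1ccc(OC)cc1)C=C | intermediate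
9 | (3R,4R,6R,7R)-3,7-bis[(4-methoxybenzyl)oxy]nona-1,8-diene-4,6-diol | C=C[C@@H](OCc1ccc(OC)cc1)[C@H](O)C[C@@H](O)[C@H](OCc1ccc(OC)cc1)C=C | intermediate
10 | (3R,4R,6R,7R)-4,6-bis(TBSO)-3,7-bis(PMBO)nona-1,8-diene | C=C[C@@H](OCc1ccc(OC)cc1)[C@H](O[Si](C)(C)C(C)(C)C)C[C@@H](O[Si](C)(C)C(C)(C)C)[C@H](OCc1ccc(OC)cc1)C=C | intermediate
11 | 1,9-bis(9-borabicyclo[3.3.1]nonan-9-yl)nonane derived from 10 (boron on C4 and C12) | C1CC2CCCC(C1)B2CC[C@@H](OCc1ccc(OC)cc1)[C@H](O[Si](C)(C)C(C)(C)C)C[C@@H](O[Si](C)(C)C(C)(C)C)[C@H](OCc1ccc(OC)cc1)CCB1C2CCCC1CCC2 | intermediate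
12 | (3R,4R,6R,7R)-4,6-bis(TBSO)-3,7-bis(PMBO)nonane-1,9-diol | OCC[C@@H](OCc1ccc(OC)cc1)[C@H](O[Si](C)(C)C(C)(C)C)C[C@@H](O[Si](C)(C)C(C)(C)C)[C@H](OCc1ccc(OC)cc1)CCO | intermediate
13 | (3R,4R,6R)-4,6-bis(TBSO)-3-(PMBO)-6-[(2R,4R)-2-(4-methoxyphenyl)-1,3-dioxan-4-yl]hexan-1-ol | COc1ccc(cc1)[C@@H]1OCC[C@@H](O1)[C@H](O[Si](C)(C)C(C)(C)C)C[C@@H](O[Si](C)(C)C(C)(C)C)[C@H](OCc1ccc(OC)cc1)CCO | intermediate
14 | (3R,4R,6R)-4,6-bis(TBSO)-3-(PMBO)-6-[(2R,4R)-2-(4-methoxyphenyl)-1,3-dioxan-4-yl]hexanal | COc1ccc(cc1)[C@@H]1OCC[C@@H](O1)[C@H](O[Si](C)(C)C(C)(C)C)C[C@@H](O[Si](C)(C)C(C)(C)C)[C@H](OCc1ccc(OC)cc1)CC=O | intermediate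
15 | O12-diisopinocampheylborinate of 16 | COc1ccc(cc1)[C@@H]1OCC[C@@H](O1)[C@H](O[Si](C)(C)C(C)(C)C)C[C@@H](O[Si](C)(C)C(C)(C)C)[C@H](OCc1ccc(OC)cc1)C[C@@H](OB([C@@H]1C[C@@H]2C[C@H]([C@H]1C)C2(C)C)[C@@H]1C[C@@H]2C[C@H]([C@H]1C)C2(C)C)[C@H](Cl)C=C | intermediate
16 | (3R,4R,6R,7R,9R)-7,9-bis(TBSO)-3-chloro-6-(PMBO)-9-[(2R,4R)-2-(4-methoxyphenyl)-1,3-dioxan-4-yl]non-1-en-4-ol | COc1ccc(cc1)[C@@H]1OCC[C@@H](O1)[C@H](O[Si](C)(C)C(C)(C)C)C[C@@H](O[Si](C)(C)C(C)(C)C)[C@H](OCc1ccc(OC)cc1)C[C@@H](O)[C@H](Cl)C=C | intermediate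
17 | saturated analogue of 16 (12R,13R chlorohydrin with ethyl end) | COc1ccc(cc1)[C@@H]1OCC[C@@H](O1)[C@H](O[Si](C)(C)C(C)(C)C)C[C@@H](O[Si](C)(C)C(C)(C)C)[C@H](OCc1ccc(OC)cc1)C[C@@H](O)[C@H](Cl)CC | intermediate
18 | (6R,7R,9R,10R,12R,13R)-13-chloro-4,6,12-triol (O7/O9 TBS, O10 PMB) | OCC[C@@H](O)[C@H](O[Si](C)(C)C(C)(C)C)C[C@@H](O[Si](C)(C)C(C)(C)C)[C@H](OCc1ccc(OC)cc1)C[C@@H](O)[C@H](Cl)CC | intermediate
19 | (6R,7R,9R,10R,12R,13S)-cis-12,13-epoxy-4,6-diol (O7/O9 TBS, O10 PMB) | OCC[C@@H](O)[C@H](O[Si](C)(C)C(C)(C)C)C[C@@H](O[Si](C)(C)C(C)(C)C)[C@H](OCc1ccc(OC)cc1)C[C@H]1O[C@H]1CC | intermediate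
20 | O4,O6-bis(tributylstannyl) ether of 19 | CCCC[Sn](CCCC)(CCCC)OCC[C@@H](O[Sn](CCCC)(CCCC)CCCC)[C@H](O[Si](C)(C)C(C)(C)C)C[C@@H](O[Si](C)(C)C(C)(C)C)[C@H](OCc1ccc(OC)cc1)C[C@H]1O[C@H]1CC | intermediate
21 | O4,O13-bis(tributylstannyl) ether of 22 | CCCC[Sn](CCCC)(CCCC)OCC[C@H]1O[C@H]([C@H](CC)O[Sn](CCCC)(CCCC)CCCC)C[C@@H](OCc2ccc(OC)cc2)[C@H](O[Si](C)(C)C(C)(C)C)C[C@H]1O[Si](C)(C)C(C)(C)C | intermediate
22 | (6R,7R,9R,10R,12S,13S)-oxocane with 2-hydroxyethyl at C6 and (S)-1-hydroxypropyl at C12 (O7/O9 TBS, O10 PMB) | OCC[C@H]1O[C@H]([C@H](CC)O)C[C@@H](OCc2ccc(OC)cc2)[C@H](O[Si](C)(C)C(C)(C)C)C[C@H]1O[Si](C)(C)C(C)(C)C | intermediate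
23 | C4 aldehyde of 22 | O=CC[C@H]1O[C@H]([C@H](CC)O)C[C@@H](OCc2ccc(OC)cc2)[C@H](O[Si](C)(C)C(C)(C)C)C[C@H]1O[Si](C)(C)C(C)(C)C | intermediate
24 | (3Z)-1-(triisopropylsilyl)pent-2-en-4-ynyl oxocane (O7/O9 TBS, O10 PMB, C13 hydroxyl free) | CC(C)[Si](C(C)C)(C(C)C)C#C/C=C\C[C@H]1O[C@H]([C@H](CC)O)C[C@@H](OCc2ccc(OC)cc2)[C@H](O[Si](C)(C)C(C)(C)C)C[C@H]1O[Si](C)(C)C(C)(C)C | intermediate
25 | (3Z)-enyne oxocane 7,9,13-triol, O10 PMB | C#C/C=C\C[C@H]1O[C@H]([C@H](CC)O)C[C@@H](OCc2ccc(OC)cc2)[C@H](O)C[C@H]1O | intermediate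
26 | (3Z)-enyne oxocane 7,9,13-triacetate, O10 PMB | C#C/C=C\C[C@H]1O[C@H]([C@H](CC)OC(C)=O)C[C@@H](OCc2ccc(OC)cc2)[C@H](OC(C)=O)C[C@H]1OC(C)=O | intermediate
27 | CNP0171306.2, (6R,7R,9R,10R,12S,13S,3Z) | C#C/C=C\C[C@H]1O[C@H]([C@H](CC)OC(C)=O)C[C@@H](O)[C@H](OC(C)=O)C[C@H]1OC(C)=O | target

Total steps: 16. Longest linear sequence: 16 (steps 1–16 from 1; compound 5 enters at step 3).

Steps most likely to fail

Step 3 (the labelled step). The allenyl ether may decompose or isomerise under the hydride catalyst. The (Z)-allyl geometry may erode, with loss of the syn relation. The reaction may stall after the first addition, or the β-hydroxy aldehyde stage may dehydrate.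
The fallback sets out from 5 and returns at 9, using only known iterative allylborane chemistry.
- Monosilylation of 5 (NaH, TBSCl) gives 3-[(tert-butyldimethylsilyl)oxy]propan-1-ol F1.
- Oxidation (TEMPO, PhI(OAc)2) gives 3-[(tert-butyldimethylsilyl)oxy]propanal F2.
- Addition of the (Z)-γ-(4-methoxybenzyloxy)allyl-diisopinocampheylborane made from allyl PMB ether, s-BuLi, (−)-Ipc2BOMe and BF3·OEt2 gives the syn adduct (3R,4R)-1-[(tert-butyldimethylsilyl)oxy]-4-[(4-methoxybenzyl)oxy]hex-5-en-3-ol F3.
- Bu4NF converts F3 into 7, and selective oxidation of the primary alcohol (TEMPO, PhI(OAc)2) gives 8.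
- A second addition of the same borane under reagent control gives 9.

Step 11. The eight-membered closure is slow. It may be overtaken by participation of the C9 silyl ether oxygen in a five-membered mode, by silyl migration from O7 to O6, or by Lewis-acid loss of the PMB ether.
The fallback sets out from 14 and returns at 22. It replaces the epoxide by a cyclic sulfate, a much more reactive electrophile that is opened irreversibly.
- Aldehyde 14 reacts with the (+)-α-pinene-derived (E)-γ-(1,3,2-dioxaborinan-2-yl)allyl-diisopinocampheylborane, and oxidative work-up gives the anti (12R,13S)-vinyl diol F4.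
- Diimide gives the saturated anti diol F5.
- 1,1'-Sulfonyldiimidazole and DBU close the acetal-protected cyclic sulfate F6 without any ruthenium oxidant, so the anisyl groups survive.
- PPTS in MeOH removes the acetal to give the 4,6-diol cyclic sulfate F7.
- NaH in THF under dilution lets the C6 alkoxide open the sulfate at C12 with inversion, giving the oxocane C13 sulfate monoester sodium salt F8.
- Mild aqueous acid hydrolyses F8 to 22.

Step 13. The lithium reagent may enolise the aldehyde, with β-elimination of the ring oxygen, or the Z selectivity may erode.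
The fallback sets out from 23 and returns at 24. It exchanges the Peterson route for a Wittig-type olefination plus cross-coupling.
- Stork–Zhao olefination (Ph3PCH2I iodide, NaN(SiMe3)2, THF–HMPA, −78 °C) gives the (Z)-vinyl iodide oxocane F9.
- Sonogashira coupling of F9 with (triisopropylsilyl)acetylene (Pd(PPh3)4, CuI, Et3N) gives 24.

Further compounds
F1 | step 3 | 3-[(tert-butyldimethylsilyl)oxy]propan-1-ol | CC(C)(C)[Si](C)(C)OCCCO
F2 | step 3 | 3-[(tert-butyldimethylsilyl)oxy]propanal | CC(C)(C)[Si](C)(C)OCCC=O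
F3 | step 3 | (3R,4R)-1-[(tert-butyldimethylsilyl)oxy]-4-[(4-methoxybenzyl)oxy]hex-5-en-3-ol | CC(C)(C)[Si](C)(C)OCC[C@@H](O)[C@H](OCc1ccc(OC)cc1)C=C
F4 | step 11 | anti (12R,13S)-vinyl diol (O4/O6 acetal, O7/O9 TBS, O10 PMB) | COc1ccc(cc1)[C@@H]1OCC[C@@H](O1)[C@H](O[Si](C)(C)C(C)(C)C)C[C@@H](O[Si](C)(C)C(C)(C)C)[C@H](OCc1ccc(OC)cc1)C[C@@H](O)[C@@H](O)C=C
F5 | step 11 | saturated anti diol | COc1ccc(cc1)[C@@H]1OCC[C@@H](O1)[C@H](O[Si](C)(C)C(C)(C)C)C[C@@H](O[Si](C)(C)C(C)(C)C)[C@H](OCc1ccc(OC)cc1)C[C@@H](O)[C@@H](O)CC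
F6 | step 11 | acetal-protected cyclic sulfate | COc1ccc(cc1)[C@@H]1OCC[C@@H](O1)[C@H](O[Si](C)(C)C(C)(C)C)C[C@@H](O[Si](C)(C)C(C)(C)C)[C@H](OCc1ccc(OC)cc1)C[C@H]1OS(=O)(=O)O[C@H]1CC
F7 | step 11 | 4,6-diol cyclic sulfate | OCC[C@@H](O)[C@H](O[Si](C)(C)C(C)(C)C)C[C@@H](O[Si](C)(C)C(C)(C)C)[C@H](OCc1ccc(OC)cc1)C[C@H]1OS(=O)(=O)O[C@H]1CC
F8 | step 11 | oxocane C13 sulfate monoester sodium salt | OCC[C@H]1O[C@H]([C@H](CC)OS(=O)(=O)[O-])C[C@@H](OCc2ccc(OC)cc2)[C@H](O[Si](C)(C)C(C)(C)C)C[C@H]1O[Si](C)(C)C(C)(C)C.[Na+]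
F9 | step 13 | (Z)-vinyl iodide oxocane | I/C=C\C[C@H]1O[C@H]([C@H](CC)O)C[C@@H](OCc2ccc(OC)cc2)[C@H](O[Si](C)(C)C(C)(C)C)C[C@H]1O[Si](C)(C)C(C)(C)C
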